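**Plan**
1. Late cuts: CO2H ← CO2Et and C≡C–Br ← C≡C–SiMe3. The main cut is the C6–C7 σ-bond of the side chain (numbered C2 = ring-bound CH(CH3) to C13 = CBr), giving enyne ester 14 and alkyl bromide 21.
2. Enabling feature: C5=C6 is a trisubstituted E-olefin (H on C5; CH3 and C7H2 on C6) conjugated with C3=C4, i.e. the syn H/C adduct of a methyl-capped C5≡C6 alkyne. Hydrozirconation (Zr to C6), Zr→Zn exchange and Pd-catalysed alkenyl–alkyl coupling therefore join the halves and fix 5E in one flask; no ring forms there.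
3. Enyne 14: C3=C4 by Takai olefination and Sonogashira coupling, the butanoate arm by vinyl hydroboration and two-carbon homologation, the cyclopropane (the only ring, made early in step 5) by ligand-controlled Simmons–Smith reaction of an E-allylic alcohol.
4. Bromide 21: four steps from citronellal (alkyne homologation, silylation, ozonolysis/reduction, bromination).
5. Stereochemistry: C2 from (S)-Roche ester; ring C1/C2 from the chiral dioxaborolane (trans from the E-alkene); C10 from (R)-citronellal; 3E from the Takai reaction; 5E from syn-hydrozirconation.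

Key step: step 17

Remark: the (4S,5S)-dioxaborolane ligand is assumed to induce the mirror-image sense of the (4R,5R) ligand, which turns (E)-cinnamyl alcohol into the (1S,2S) carbinol, and to override the allylic methyl stereocentre of 5.

**Step 1**
Reactants: 1 methyl (2S)-3-hydroxy-2-methylpropanoate [(S)-Roche ester]
Product: 2 methyl (2S)-3-[(tert-butyldimethylsilyl)oxy]-2-methylpropanoate
Conditions: TBSCl, imidazole, CH2Cl2, 0 °C → rt
Reagents that add atoms: tert-butyldimethylsilyl chloride, CC(C)(C)[Si](C)(C)Cl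
Why: Imidazole-promoted silyl ether formation at the primary alcohol; the stereocentre is not involved.

**Step 2**
Reactants: 2 methyl (2S)-3-[(tert-butyldimethylsilyl)oxy]-2-methylpropanoate
Product: 3 (2S)-3-[(tert-butyldimethylsilyl)oxy]-2-methylpropanal
Conditions: DIBAL-H (1.1 equiv), CH2Cl2, −78 °C; Rochelle salt work-up; used crude
Reagents that add atoms: none
Why: Partial ester reduction with DIBAL-H stops at the aluminium hemiacetal at −78 °C, and cold neutral work-up should keep the α-stereocentre intact.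

**Step 3**
Reactants: 3 (2S)-3-[(tert-butyldimethylsilyl)oxy]-2-methylpropanal
Product: 4 ethyl (2E,4R)-5-[(tert-butyldimethylsilyl)oxy]-4-methylpent-2-enoate
Conditions: (EtO)2P(O)CH2CO2Et, NaH, THF, 0 °C
Reagents that add atoms: triethyl phosphonoacetate, CCOC(=O)CP(=O)(OCC)OCC
Why: Horner–Wadsworth–Emmons olefination with a stabilised phosphonate should give the E-enoate, and the short cold reaction should not epimerise the α-centre.

**Step 4**
Reactants: 4 ethyl (2E,4R)-5-[(tert-butyldimethylsilyl)oxy]-4-methylpent-2-enoate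
Product: 5 (2E,4R)-5-[(tert-butyldimethylsilyl)oxy]-4-methylpent-2-en-1-ol
Conditions: DIBAL-H (2.2 equiv), CH2Cl2, −78 °C
Reagents that add atoms: none
Why: DIBAL-H reduces the enoate by 1,2-addition to the allylic alcohol without touching the alkene or the silyl ether.

**Step 5**
Reactants: 5 (2E,4R)-5-[(tert-butyldimethylsilyl)oxy]-4-methylpent-2-en-1-ol
Product: 6 [(1R,2S)-2-[(2R)-1-[(tert-butyldimethylsilyl)oxy]propan-2-yl]cyclopropyl]methanol
Conditions: Zn(CH2I)2·DME (from Et2Zn, CH2I2, DME), (4S,5S)-2-butyl-N,N,N′,N′-tetramethyl-1,3,2-dioxaborolane-4,5-dicarboxamide (1.2 equiv), CH2Cl2, −10 °C → rt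
Reagents that add atoms: diiodomethane, ICI
Why: Simmons–Smith cyclopropanation in its dioxaborolane-mediated (Charette) form: the zinc alkoxide of 5 is held by the boron ligand, which is not consumed and directs the stereospecific syn transfer of CH2 to one face of the E-alkene, so the ring should be trans and both ring stereocentres are set by the ligand.

**Step 6**
Reactants: 6 [(1R,2S)-2-[(2R)-1-[(tert-butyldimethylsilyl)oxy]propan-2-yl]cyclopropyl]methanol
Product: 7 (1R,2S)-2-[(2R)-1-[(tert-butyldimethylsilyl)oxy]propan-2-yl]cyclopropane-1-carbaldehyde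
Conditions: Dess–Martin periodinane, NaHCO3, CH2Cl2, 0 °C → rt
Reagents that add atoms: none
Why: Dess–Martin oxidation of a primary alcohol under buffered, non-acidic conditions that spare the cyclopropane and the silyl ether.

**Step 7**
Reactants: 7 (1R,2S)-2-[(2R)-1-[(tert-butyldimethylsilyl)oxy]propan-2-yl]cyclopropane-1-carbaldehyde
Product: 8 tert-butyl{(2R)-2-[(1R,2S)-2-ethenylcyclopropyl]propoxy}dimethylsilane
Conditions: Ph3PCH3Br, KHMDS, THF, 0 °C
Reagents that add atoms: methyltriphenylphosphonium bromide, [Br-].C[P+](c1ccccc1)(c1ccccc1)c1ccccc1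
Why: Wittig methylenation of an unhindered aldehyde; the trans ring stereochemistry is already the stable one.

**Step 8**
Reactants: 8 tert-butyl{(2R)-2-[(1R,2S)-2-ethenylcyclopropyl]propoxy}dimethylsilane
Product: 10 ethyl 4-[(1R,2R)-2-[(2R)-1-[(tert-butyldimethylsilyl)oxy]propan-2-yl]cyclopropyl]butanoate, via alkylborane 9 (not isolated)
Conditions: 9-BBN, THF, 0 °C → rt; then BrCH2CO2Et, t-BuOK, t-BuOH/THF, 0 °C
Reagents that add atoms: ethyl bromoacetate, BrCC(=O)OCC
Why: Anti-Markovnikov hydroboration followed by organoborane α-alkylation of the bromoacetate enolate (boron ate complex, 1,2-shift of the primary alkyl group with loss of bromide, protonolysis by t-BuOH) adds the CH2CO2Et unit without a cyclopropylcarbinyl radical or cation ever forming.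

**Step 9**
Reactants: 10 ethyl 4-[(1R,2R)-2-[(2R)-1-[(tert-butyldimethylsilyl)oxy]propan-2-yl]cyclopropyl]butanoate
Product: 11 ethyl 4-[(1R,2R)-2-[(2R)-1-hydroxypropan-2-yl]cyclopropyl]butanoate
Conditions: HF·pyridine, THF/pyridine, 0 °C → rt
Reagents that add atoms: none
Why: Fluoride-driven cleavage of a primary silyl ether under buffered conditions that leave the ethyl ester and the ring untouched.

**Step 10**
Reactants: 11 ethyl 4-[(1R,2R)-2-[(2R)-1-hydroxypropan-2-yl]cyclopropyl]butanoate
Product: 12 ethyl 4-[(1R,2R)-2-[(2R)-1-oxopropan-2-yl]cyclopropyl]butanoate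
Conditions: Dess–Martin periodinane, NaHCO3, CH2Cl2, 0 °C; used crude
Reagents that add atoms: none
Why: Dess–Martin oxidation under buffered conditions should deliver the α-branched aldehyde without epimerisation if it is used at once.

**Step 11**
Reactants: 12 ethyl 4-[(1R,2R)-2-[(2R)-1-oxopropan-2-yl]cyclopropyl]butanoate
Product: 13 ethyl 4-[(1R,2R)-2-[(2R,3E)-4-iodobut-3-en-2-yl]cyclopropyl]butanoate
Conditions: CrCl2, CHI3, THF/dioxane, 0 °C → rt
Reagents that add atoms: iodoform, IC(I)I
Why: Takai olefination: the gem-dichromium reagent adds to the aldehyde and eliminates to the E-vinyl iodide under non-basic conditions that tolerate the ester and the α-stereocentre.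

**Step 12**
Reactants: 13 ethyl 4-[(1R,2R)-2-[(2R,3E)-4-iodobut-3-en-2-yl]cyclopropyl]butanoate
Product: 14 ethyl 4-[(1R,2R)-2-[(2S,3E)-hept-3-en-5-yn-2-yl]cyclopropyl]butanoate
Conditions: propyne, PdCl2(PPh3)2 (cat.), CuI (cat.), Et3N, THF, 0 °C → rt
Reagents that add atoms: propyne, CC#C
Why: Sonogashira coupling of an alkenyl iodide proceeds with retention of the E geometry (the descriptor at C2 changes from R to S only through CIP priorities).

**Step 13**
Reactants: 15 (3R)-3,7-dimethyloct-6-enal [(R)-citronellal]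
Product: 16 (4R)-4,8-dimethylnon-7-en-1-yne
Conditions: dimethyl (1-diazo-2-oxopropyl)phosphonate, K2CO3, MeOH, 0 °C → rt
Reagents that add atoms: dimethyl (1-diazo-2-oxopropyl)phosphonate, CC(=O)C(=[N+]=[N-])P(=O)(OC)OC
Why: Seyferth–Gilbert homologation in the Ohira–Bestmann form turns the aldehyde into the terminal alkyne; the stereocentre is β to the carbonyl and cannot epimerise.

**Step 14**
Reactants: 16 (4R)-4,8-dimethylnon-7-en-1-yne
Product: 18 [(4R)-4,8-dimethylnon-7-en-1-yn-1-yl]trimethylsilane, via lithium acetylide 17 (not isolated)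
Conditions: n-BuLi, THF, −78 °C; TMSCl, −78 °C → rt
Reagents that add atoms: chlorotrimethylsilane, C[Si](C)(C)Cl
Why: Deprotonation of the terminal alkyne and C-silylation of the acetylide masks the alkyne C–H for the later organometallic steps.

**Step 15**
Reactants: 18 [(4R)-4,8-dimethylnon-7-en-1-yn-1-yl]trimethylsilane
Product: 20 (4R)-4-methyl-7-(trimethylsilyl)hept-6-yn-1-ol, via aldehyde 19 (not isolated)
Conditions: O3, CH2Cl2/MeOH, −78 °C (Sudan III end-point); then NaBH4, −78 → 0 °C
Reagents that add atoms: ozone, [O-][O+]=O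
Why: Ozonolysis with reductive work-up: the electron-rich trisubstituted alkene is cleaved far faster than the alkynylsilane, and borohydride reduces the aldehyde in the same flask.

**Step 16**
Reactants: 20 (4R)-4-methyl-7-(trimethylsilyl)hept-6-yn-1-ol
Product: 21 [(4R)-7-bromo-4-methylhept-1-yn-1-yl]trimethylsilane
Conditions: CBr4, PPh3, CH2Cl2, 0 °C
Reagents that add atoms: carbon tetrabromide, BrC(Br)(Br)Br
Why: Appel bromination of a primary alcohol by SN2 displacement of the alkoxyphosphonium ion; the remote stereocentre is untouched.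

**Step 17**
Reactants: 14 ethyl 4-[(1R,2R)-2-[(2S,3E)-hept-3-en-5-yn-2-yl]cyclopropyl]butanoate; 21 [(4R)-7-bromo-4-methylhept-1-yn-1-yl]trimethylsilane
Product: 24 ethyl 4-[(1R,2R)-2-[(2S,3E,5E,10R)-6,10-dimethyl-13-(trimethylsilyl)trideca-3,5-dien-12-yn-2-yl]cyclopropyl]butanoate, via dienylzirconocene chloride 22 (not isolated), via dienylzinc chloride 23 (not isolated)
Conditions: Cp2Zr(H)Cl (1.3 equiv), THF, rt, dark; ZnCl2, THF, 0 °C; then 21 (1.3 equiv), Pd2(dba)3 (cat.), PCyp3 (cat.), N-methylimidazole, THF/NMP, 80 °C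
Reagents that add atoms: none
Why: Cp2Zr(H)Cl adds H–Zr syn across the C5≡C6 triple bond of 14 and, with the small excess of hydride that allows equilibration, the metal should settle on the less hindered methyl-bearing C6 to give 22, which exchanges Zr for Zn with retention (23); Pd(0)/PCyp3 then inserts into the primary C–Br bond of 21, 23 transmetalates and reductive elimination forges the C6–C7 bond. The closest known reaction types are the hydrozirconation–iodination of methyl-capped alkynes and the Pd/trialkylphosphine Negishi coupling of alkenylzinc halides, made by hydrozirconation–transmetalation, with unactivated primary alkyl bromides. No ring is closed and no sp3 stereocentre is made; the new stereo-element is the trisubstituted 5E olefin, fixed by the syn delivery of H and Zr and by stereoretentive Zr→Zn→Pd transfer, while 3E and the four stereocentres are carried through untouched. The selectivity needed is regiochemical (Zr on C6, not C5), which the steric contrast between CH3 and the branched alkenyl substituent should secure, and chemoselective (alkyne before the 1,2-disubstituted olefin and the ethyl ester), which rests on the faster hydrozirconation of alkynes and on keeping the hydride to a small excess. Bromide 21 is added only after ZnCl2 so that its alkynylsilane does not meet Zr–H, and the bulky electron-rich phosphine with N-methylimidazole is there to suppress β-hydride elimination of the alkylpalladium intermediate.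

**Step 18**
Reactants: 24 ethyl 4-[(1R,2R)-2-[(2S,3E,5E,10R)-6,10-dimethyl-13-(trimethylsilyl)trideca-3,5-dien-12-yn-2-yl]cyclopropyl]butanoate
Product: 25 ethyl 4-[(1R,2R)-2-[(2S,3E,5E,10R)-13-bromo-6,10-dimethyltrideca-3,5-dien-12-yn-2-yl]cyclopropyl]butanoate
Conditions: NBS (1.1 equiv), AgNO3 (cat.), acetone, rt, dark
Reagents that add atoms: N-bromosuccinimide, O=C1CCC(=O)N1Br
Why: Silver(I)-catalysed desilylative bromination: Ag+ converts the alkynylsilane into a silver acetylide that NBS should brominate faster than it attacks the diene.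

**Step 19**
Reactants: 25 ethyl 4-[(1R,2R)-2-[(2S,3E,5E,10R)-13-bromo-6,10-dimethyltrideca-3,5-dien-12-yn-2-yl]cyclopropyl]butanoate
Product: 26 4-[(1R,2R)-2-[(2S,3E,5E,10R)-13-bromo-6,10-dimethyltrideca-3,5-dien-12-yn-2-yl]cyclopropyl]butanoic acid
Conditions: LiOH·H2O, THF/H2O, rt; then cold aq. HCl to pH 4
Reagents that add atoms: lithium hydroxide monohydrate, [Li+].[OH-].O
Why: Saponification of the ethyl ester; 1-bromoalkynes tolerate aqueous hydroxide at room temperature and no stereocentre is α to the carbonyl.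

**Compound list**
1 | methyl (2S)-3-hydroxy-2-methylpropanoate [(S)-Roche ester] | OC[C@H](C)C(=O)OC | starting material
2 | methyl (2S)-3-[(tert-butyldimethylsilyl)oxy]-2-methylpropanoate | CC(C)(C)[Si](C)(C)OC[C@H](C)C(=O)OC | intermediate
3 | (2S)-3-[(tert-butyldimethylsilyl)oxy]-2-methylpropanal | CC(C)(C)[Si](C)(C)OC[C@H](C)C=O | intermediate
4 | ethyl (2E,4R)-5-[(tert-butyldimethylsilyl)oxy]-4-methylpent-2-enoate | CC(C)(C)[Si](C)(C)OC[C@H](C)/C=C/C(=O)OCC | intermediate
5 | (2E,4R)-5-[(tert-butyldimethylsilyl)oxy]-4-methylpent-2-en-1-ol | CC(C)(C)[Si](C)(C)OC[C@H](C)/C=C/CO | intermediate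
6 | [(1R,2S)-2-[(2R)-1-[(tert-butyldimethylsilyl)oxy]propan-2-yl]cyclopropyl]methanol | CC(C)(C)[Si](C)(C)OC[C@H](C)[C@@H]1C[C@H]1CO | intermediate
7 | (1R,2S)-2-[(2R)-1-[(tert-butyldimethylsilyl)oxy]propan-2-yl]cyclopropane-1-carbaldehyde | CC(C)(C)[Si](C)(C)OC[C@H](C)[C@@H]1C[C@H]1C=O | intermediate
8 | tert-butyl{(2R)-2-[(1R,2S)-2-ethenylcyclopropyl]propoxy}dimethylsilane | CC(C)(C)[Si](C)(C)OC[C@H](C)[C@@H]1C[C@H]1C=C | intermediate
9 | 9-{2-[(1R,2R)-2-[(2R)-1-[(tert-butyldimethylsilyl)oxy]propan-2-yl]cyclopropyl]ethyl}-9-borabicyclo[3.3.1]nonane (formed in situ) | CC(C)(C)[Si](C)(C)OC[C@H](C)[C@@H]1C[C@H]1CCB1C2CCCC1CCC2 | intermediate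
10 | ethyl 4-[(1R,2R)-2-[(2R)-1-[(tert-butyldimethylsilyl)oxy]propan-2-yl]cyclopropyl]butanoate | CC(C)(C)[Si](C)(C)OC[C@H](C)[C@@H]1C[C@H]1CCCC(=O)OCC | intermediate
11 | ethyl 4-[(1R,2R)-2-[(2R)-1-hydroxypropan-2-yl]cyclopropyl]butanoate | OC[C@H](C)[C@@H]1C[C@H]1CCCC(=O)OCC | intermediate
12 | ethyl 4-[(1R,2R)-2-[(2R)-1-oxopropan-2-yl]cyclopropyl]butanoate | O=C[C@H](C)[C@@H]1C[C@H]1CCCC(=O)OCC | intermediate
13 | ethyl 4-[(1R,2R)-2-[(2R,3E)-4-iodobut-3-en-2-yl]cyclopropyl]butanoate | I/C=C/[C@H](C)[C@@H]1C[C@H]1CCCC(=O)OCC | intermediate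
14 | ethyl 4-[(1R,2R)-2-[(2S,3E)-hept-3-en-5-yn-2-yl]cyclopropyl]butanoate | CC#C/C=C/[C@H](C)[C@@H]1C[C@H]1CCCC(=O)OCC | intermediate
15 | (3R)-3,7-dimethyloct-6-enal [(R)-citronellal] | O=CC[C@H](C)CCC=C(C)C | starting material
16 | (4R)-4,8-dimethylnon-7-en-1-yne | C#CC[C@H](C)CCC=C(C)C | intermediate
17 | lithium (4R)-4,8-dimethylnon-7-en-1-yn-1-ide (formed in situ) | [Li]C#CC[C@H](C)CCC=C(C)C | intermediate
18 | [(4R)-4,8-dimethylnon-7-en-1-yn-1-yl]trimethylsilane | C[Si](C)(C)C#CC[C@H](C)CCC=C(C)C | intermediate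
19 | (4R)-4-methyl-7-(trimethylsilyl)hept-6-ynal (formed in situ) | C[Si](C)(C)C#CC[C@H](C)CCC=O | intermediate
20 | (4R)-4-methyl-7-(trimethylsilyl)hept-6-yn-1-ol | C[Si](C)(C)C#CC[C@H](C)CCCO | intermediate
21 | [(4R)-7-bromo-4-methylhept-1-yn-1-yl]trimethylsilane | C[Si](C)(C)C#CC[C@H](C)CCCBr | intermediate
22 | chlorobis(cyclopentadienyl)[(2E,4E,6S)-6-[(1R,2R)-2-(4-ethoxy-4-oxobutyl)cyclopropyl]hepta-2,4-dien-2-yl]zirconium (formed in situ; Cp rings drawn η1) | C/C(=C\C=C\[C@H](C)[C@@H]1C[C@H]1CCCC(=O)OCC)[Zr](Cl)(C1C=CC=C1)C1C=CC=C1 | intermediate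
23 | chloro[(2E,4E,6S)-6-[(1R,2R)-2-(4-ethoxy-4-oxobutyl)cyclopropyl]hepta-2,4-dien-2-yl]zinc (formed in situ) | C/C(=C\C=C\[C@H](C)[C@@H]1C[C@H]1CCCC(=O)OCC)[Zn]Cl | intermediate
24 | ethyl 4-[(1R,2R)-2-[(2S,3E,5E,10R)-6,10-dimethyl-13-(trimethylsilyl)trideca-3,5-dien-12-yn-2-yl]cyclopropyl]butanoate | C/C(=C\C=C\[C@H](C)[C@@H]1C[C@H]1CCCC(=O)OCC)CCC[C@@H](C)CC#C[Si](C)(C)C | intermediate
25 | ethyl 4-[(1R,2R)-2-[(2S,3E,5E,10R)-13-bromo-6,10-dimethyltrideca-3,5-dien-12-yn-2-yl]cyclopropyl]butanoate | C/C(=C\C=C\[C@H](C)[C@@H]1C[C@H]1CCCC(=O)OCC)CCC[C@@H](C)CC#CBr | intermediate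
26 | 4-[(1R,2R)-2-[(2S,3E,5E,10R)-13-bromo-6,10-dimethyltrideca-3,5-dien-12-yn-2-yl]cyclopropyl]butanoic acid | C/C(=C\C=C\[C@H](C)[C@@H]1C[C@H]1CCCC(=O)O)CCC[C@@H](C)CC#CBr | target

**Step count**
Total: 19 steps. Longest linear sequence: 15 steps (steps 1–12, then 17–19).

**Steps most likely to fail**

Step 17. The risk is slow transmetalation of the α-methyl-branched dienylzinc to palladium together with β-hydride elimination of the alkylpalladium species, and partial reduction of the ester if hydrozirconation has to be forced. The fallback reverses the polarity of the same bond formation and sets out from 14 and 21. Enyne 14 is hydrozirconated as before and the zirconocene 22 is quenched with I2 (THF, 0 °C) to give ethyl 4-[(1R,2R)-2-[(2S,3E,5E)-6-iodohepta-3,5-dien-2-yl]cyclopropyl]butanoate F1. Bromide 21 is converted by zinc insertion (Zn dust, cat. I2, DMA, 80 °C) into [(4R)-4-methyl-7-(trimethylsilyl)hept-6-yn-1-yl]zinc bromide F2. Negishi coupling of F1 with F2 (Pd(PPh3)4, THF/DMA, rt), in which the alkenyl iodide undergoes the easy oxidative addition, comes back to the route at 24.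

Step 8. The risk is migration of a ring B–C bond of the borabicycle in place of the primary alkyl group, or self-condensation of the bromoacetate enolate before it is captured by boron. The fallback builds the arm by olefination and sets out from 7. A Wittig reaction with the ylide from (2-carboxyethyl)triphenylphosphonium bromide (2 equiv NaHMDS, THF, −78 °C → rt) should give (3Z)-4-[(1S,2R)-2-[(2R)-1-[(tert-butyldimethylsilyl)oxy]propan-2-yl]cyclopropyl]but-3-enoic acid F3. Esterification (EtOH, EDC·HCl, cat. DMAP, CH2Cl2) gives ethyl (3Z)-4-[(1S,2R)-2-[(2R)-1-[(tert-butyldimethylsilyl)oxy]propan-2-yl]cyclopropyl]but-3-enoate F4. Diimide reduction of F4 (2-nitrobenzenesulfonyl hydrazide, Et3N, CH2Cl2, rt), which does not open the cyclopropane, comes back to the route at 10.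

Step 18. The risk is electrophilic attack of the Ag+/NBS bromine source on the electron-rich trisubstituted diene in competition with bromination at the alkynyl carbon. The fallback moves the bromination to an anionic manifold and sets out from 24. LiOH (THF/MeOH/H2O, rt) cleaves both the ester and the C(sp)–Si bond to give 4-[(1R,2R)-2-[(2S,3E,5E,10R)-6,10-dimethyltrideca-3,5-dien-12-yn-2-yl]cyclopropyl]butanoic acid F5. Alkaline hypobromite (Br2/KOH, H2O/THF, 0 °C) then brominates the acetylide of the carboxylate salt, and careful acidification comes back to the route at the target 26.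

**Further compounds**
F1 | step 17 | ethyl 4-[(1R,2R)-2-[(2S,3E,5E)-6-iodohepta-3,5-dien-2-yl]cyclopropyl]butanoate | C/C(I)=C\C=C\[C@H](C)[C@@H]1C[C@H]1CCCC(=O)OCC
F2 | step 17 | [(4R)-4-methyl-7-(trimethylsilyl)hept-6-yn-1-yl]zinc bromide | C[Si](C)(C)C#CC[C@H](C)CCC[Zn]Br
F3 | step 8 | (3Z)-4-[(1S,2R)-2-[(2R)-1-[(tert-butyldimethylsilyl)oxy]propan-2-yl]cyclopropyl]but-3-enoic acid | CC(C)(C)[Si](C)(C)OC[C@H](C)[C@@H]1C[C@H]1/C=C\CC(=O)O
F4 | step 8 | ethyl (3Z)-4-[(1S,2R)-2-[(2R)-1-[(tert-butyldimethylsilyl)oxy]propan-2-yl]cyclopropyl]but-3-enoate | CC(C)(C)[Si](C)(C)OC[C@H](C)[C@@H]1C[C@H]1/C=C\CC(=O)OCC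
F5 | step 18 | 4-[(1R,2R)-2-[(2S,3E,5E,10R)-6,10-dimethyltrideca-3,5-dien-12-yn-2-yl]cyclopropyl]butanoic acid | C/C(=C\C=C\[C@H](C)[C@@H]1C[C@H]1CCCC(=O)O)CCC[C@@H](C)CC#C
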